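**Assumption:** "CNP0295282.1" is taken to be exactly the given SMILES. Locants C5–C10 are elemane numbers: C10 = quaternary carbon, C5 = CH bearing the acrolein unit, C6 = CH–O-angeloyl, C7/C8 = lactone ring fusion (C8 bears the lactone O), C9 = CH–O-(2-methylbutanoyl). None of the stereochemical outcomes below has been tested; they rest on the models named in each step.

## Retrosynthetic overview

1. Target ⇐ allylic oxidation of a C5 isopropenyl group; the two esters go on one after the other because the C9-OH and the C6-OH are unveiled at different stages (no protecting groups).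
2. C6-OH ⇐ C6 ketone ⇐ dimethyl ketal; cis-lactone ⇐ carboxylate SN2 at a C8 bromide; C9-OH ⇐ reduction of the α-bromo ketone.
3. C5 and the C10 quaternary centre ⇐ cuprate 1,4-addition to a 2-methyl enone with aldol trapping of the enolate (then dehydration to vinyl).
4. C7 and the α-methylene acid ⇐ enantioselective phosphine-catalysed cross-Rauhut–Currier reaction of an acrylate with an achiral quinone monoketal (key step, new).
5. Ring order: the carbocycle is the dearomatised ring of 4-methoxy-2-methylphenol (step 1); the γ-lactone is closed second (step 6).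

## Route

Step 1
Reactants: 1 4-methoxy-2-methylphenol
Product: 2 4,4-dimethoxy-2-methylcyclohexa-2,5-dien-1-one
Conditions: PhI(OAc)2 (1.1 equiv), MeOH, 0 °C, 30 min
Reagents that add atoms: methanol (CO)
Why: Oxidative dearomatisation of a para-alkoxyphenol with an iodine(III) reagent in methanol gives the achiral quinone monoketal, in which both β-carbons and both α-carbons of the future ring are differentiated by the methyl group.

Step 2
Reactants: 2 4,4-dimethoxy-2-methylcyclohexa-2,5-dien-1-one; 3 methyl acrylate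
Product: 5 2-[(1R)-2,2-dimethoxy-4-methyl-5-oxocyclohex-3-en-1-yl]prop-2-enoic acid, via methyl ester 4 (not isolated)
Conditions: 2 (2 equiv), 3 (1 equiv, syringe pump, 8 h), phosphine–thiourea P* = 1-[3,5-bis(trifluoromethyl)phenyl]-3-[1-(diphenylphosphanyl)-3,3-dimethylbutan-2-yl]thiourea (10 mol %; the enantiomer that gives the (R) product), 2-naphthol (20 mol %), toluene, 0 °C to rt; then LiOH·H2O (3 equiv), THF/H2O, 0 °C; cold 1 M HCl to pH 4.5, extract, keep cold
Reagents that add atoms: lithium hydroxide ([Li+].[OH-])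
Why: Proposed new method: an enantioselective intermolecular cross-Rauhut–Currier reaction in which the chiral phosphine adds to 3 to give a β-phosphonium enolate that attacks the less substituted enone of 2 at the β-carbon next to the ketal while the thiourea N–H bonds bind the dienone carbonyl and shield one face, after which proton transfer and loss of the phosphine leave the 2-substituted acrylate and the C7 (R) stereocentre (the ester is then saponified in the same pot); the closest known reactions are the phosphine-catalysed cross-Rauhut–Currier/1,6-additions of acrylates and vinyl ketones to para-quinone methides and the enantioselective intramolecular Rauhut–Currier desymmetrisation of cyclohexadienones.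

Step 3
Reactants: 5 2-[(1R)-2,2-dimethoxy-4-methyl-5-oxocyclohex-3-en-1-yl]prop-2-enoic acid; 6 isopropenylmagnesium bromide; 7 acetaldehyde
Product: 9 2-[(1R,3S,4R)-4-(1-hydroxyethyl)-2,2-dimethoxy-4-methyl-5-oxo-3-(prop-1-en-2-yl)cyclohexyl]prop-2-enoic acid (carbinol epimers), via magnesium enolate 8 (not isolated)
Conditions: 6 (4.2 equiv), CuBr·SMe2 (1.6 equiv), THF, −78 to −30 °C; then 7 (5 equiv), −78 °C; aq NH4Cl, pH 5 work-up
Reagents that add atoms: none
Why: Tandem cuprate 1,4-addition–aldol reaction, in which the acrylate is shielded in situ as its unreactive magnesium carboxylate, the isopropenyl group adds to the 2-methyl enone trans to the C7 side chain (as in 5-substituted cyclohexenones), and the regiodefined enolate 8 takes up acetaldehyde anti to the new C5 substituent, which fixes the C10 quaternary centre.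

Step 4
Reactants: 9 2-[(1R,3S,4R)-4-(1-hydroxyethyl)-2,2-dimethoxy-4-methyl-5-oxo-3-(prop-1-en-2-yl)cyclohexyl]prop-2-enoic acid
Product: 10 2-[(1R,3S,4S)-4-ethenyl-2,2-dimethoxy-4-methyl-5-oxo-3-(prop-1-en-2-yl)cyclohexyl]prop-2-enoic acid
Conditions: POCl3 (4 equiv), pyridine, 0 to 50 °C; aq NaHCO3 (hydrolyses the mixed anhydride of the acid), then pH 5
Reagents that add atoms: none
Why: E2 dehydration of the dichlorophosphate (POCl3/pyridine) can only remove a methyl hydrogen because C10 is quaternary, so the 1-hydroxyethyl group becomes the vinyl group without touching a stereocentre.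

Step 5
Reactants: 10 2-[(1R,3S,4S)-4-ethenyl-2,2-dimethoxy-4-methyl-5-oxo-3-(prop-1-en-2-yl)cyclohexyl]prop-2-enoic acid
Product: 13 2-[(1R,3S,4S,5R,6S)-6-bromo-4-ethenyl-5-hydroxy-2,2-dimethoxy-4-methyl-3-(prop-1-en-2-yl)cyclohexyl]prop-2-enoic acid, via bis-silyl derivative 11 (not isolated), via bromoketone silyl ester 12 (not isolated)
Conditions: LiHMDS (2.3 equiv), THF, −78 °C; TMSCl (2.5 equiv); NBS (1.05 equiv), −78 °C; then NaBH4 (3 equiv), MeOH, −78 to −40 °C; pH 5 buffer
Reagents that add atoms: N-bromosuccinimide (O=C1CCC(=O)N1Br); chlorotrimethylsilane (C[Si](C)(C)Cl; its atoms stay only in intermediates 11 and 12)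
Why: Enolisation is possible only towards C8, the silyl enol ether is brominated by NBS anti to the C7 side chain, and borohydride attacks the α-bromo ketone anti to the C–Br bond (Cornforth/polar Felkin–Anh control) to give the cis-bromohydrin with C9 configured as in the target.

Step 6
Reactants: 13 2-[(1R,3S,4S,5R,6S)-6-bromo-4-ethenyl-5-hydroxy-2,2-dimethoxy-4-methyl-3-(prop-1-en-2-yl)cyclohexyl]prop-2-enoic acid
Product: 14 (3aS,5S,6S,7R,7aR)-6-ethenyl-7-hydroxy-4,4-dimethoxy-6-methyl-3-methylidene-5-(prop-1-en-2-yl)hexahydro-1-benzofuran-2(3H)-one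
Conditions: K2CO3 (1.5 equiv), DMF, rt to 40 °C
Reagents that add atoms: none
Why: Intramolecular SN2 displacement (5-exo-tet) of the C8 bromide by the carboxylate goes with inversion and so gives the cis-fused α-methylene-γ-butyrolactone trans to the C9 hydroxyl, while the cis-bromohydrin cannot close to an epoxide.

Step 7
Reactants: 15 tiglic acid
Product: 16 (2R)-2-methylbutanoic acid
Conditions: H2 (4 atm), Ru(OAc)2[(R)-H8-BINAP] (0.5 mol %), MeOH, 20 °C
Reagents that add atoms: none
Why: Noyori-type Ru–BINAP asymmetric hydrogenation of an α,β-unsaturated acid, in which the bound carboxylate directs hydrogen to one enantioface and sets the (R) α-stereocentre.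

Step 8
Reactants: 14 (3aS,5S,6S,7R,7aR)-6-ethenyl-7-hydroxy-4,4-dimethoxy-6-methyl-3-methylidene-5-(prop-1-en-2-yl)hexahydro-1-benzofuran-2(3H)-one; 16 (2R)-2-methylbutanoic acid
Product: 17 (3aS,5S,6S,7R,7aR)-6-ethenyl-4,4-dimethoxy-6-methyl-3-methylidene-2-oxo-5-(prop-1-en-2-yl)octahydro-1-benzofuran-7-yl (2R)-2-methylbutanoate
Conditions: DCC (1.5 equiv), DMAP (0.3 equiv), CH2Cl2, 0 °C to rt
Reagents that add atoms: none
Why: Steglich esterification of the only free hydroxyl (C9) under mild conditions that do not epimerise the α-stereocentre of the acid.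

Step 9
Reactants: 17 (3aS,5S,6S,7R,7aR)-6-ethenyl-4,4-dimethoxy-6-methyl-3-methylidene-2-oxo-5-(prop-1-en-2-yl)octahydro-1-benzofuran-7-yl (2R)-2-methylbutanoate
Product: 19 (3aR,4S,5S,6S,7R,7aR)-6-ethenyl-4-hydroxy-6-methyl-3-methylidene-2-oxo-5-(prop-1-en-2-yl)octahydro-1-benzofuran-7-yl (2R)-2-methylbutanoate, via C6 ketone 18 (not isolated)
Conditions: PPTS (0.2 equiv), acetone/H2O (10:1), rt; concentrate cold, toluene azeotrope; LiAlH(O-t-Bu)3 (1.5 equiv), THF, −78 °C
Reagents that add atoms: water (O)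
Why: Mild ketal hydrolysis unmasks the C6 ketone, which is reduced at once (before its β,γ-alkenes can move into conjugation) by a bulky hydride that attacks equatorially, away from the syn-axial C10 methyl, to give the axial C6 alcohol cis to the isopropenyl group (substrate control as in 3,3,5-trimethylcyclohexanone).

Step 10
Reactants: 19 (3aR,4S,5S,6S,7R,7aR)-6-ethenyl-4-hydroxy-6-methyl-3-methylidene-2-oxo-5-(prop-1-en-2-yl)octahydro-1-benzofuran-7-yl (2R)-2-methylbutanoate; 20 angelic acid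
Product: 22 (3aR,4S,5S,6S,7R,7aR)-6-ethenyl-6-methyl-3-methylidene-7-{[(2R)-2-methylbutanoyl]oxy}-2-oxo-5-(prop-1-en-2-yl)octahydro-1-benzofuran-4-yl (2Z)-2-methylbut-2-enoate, via mixed anhydride 21 (not isolated)
Conditions: 20 (4 equiv), 2,4,6-trichlorobenzoyl chloride (4 equiv), Et3N (4 equiv), toluene, rt, 2 h; then 19, toluene, 80 °C
Reagents that add atoms: 2,4,6-trichlorobenzoyl chloride (O=C(Cl)c1c(Cl)cc(Cl)cc1Cl; its atoms stay only in intermediate 21)
Why: Yamaguchi-type mixed-anhydride esterification without DMAP is the established way to angeloylate hindered secondary alcohols without Z-to-E isomerisation to the tiglate.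

Step 11
Reactants: 22 (3aR,4S,5S,6S,7R,7aR)-6-ethenyl-6-methyl-3-methylidene-7-{[(2R)-2-methylbutanoyl]oxy}-2-oxo-5-(prop-1-en-2-yl)octahydro-1-benzofuran-4-yl (2Z)-2-methylbut-2-enoate
Product: 23 (3aR,4S,5R,6S,7R,7aR)-6-ethenyl-6-methyl-3-methylidene-7-{[(2R)-2-methylbutanoyl]oxy}-2-oxo-5-(3-oxoprop-1-en-2-yl)octahydro-1-benzofuran-4-yl (2Z)-2-methylbut-2-enoate (target)
Conditions: SeO2 (2 equiv), 1,4-dioxane, 70 °C
Reagents that add atoms: selenium dioxide (O=[Se]=O)
Why: Riley allylic oxidation (ene reaction/[2,3]-shift) takes the methyl of the only electron-rich alkene with allylic hydrogens (isopropenyl), since the vinyl group has none and the acrylate-type alkenes are deactivated, to give the 2-substituted acrolein with no stereocentre affected.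

## Compound list

1 | 4-methoxy-2-methylphenol | COc1ccc(O)c(C)c1 | starting material
2 | 4,4-dimethoxy-2-methylcyclohexa-2,5-dien-1-one | CC1=CC(OC)(OC)C=CC1=O | intermediate
3 | methyl acrylate | C=CC(=O)OC | starting material
4 | methyl 2-[(1R)-2,2-dimethoxy-4-methyl-5-oxocyclohex-3-en-1-yl]prop-2-enoate | CC1=CC(OC)(OC)[C@@H](C(=C)C(=O)OC)CC1=O | intermediate
5 | 2-[(1R)-2,2-dimethoxy-4-methyl-5-oxocyclohex-3-en-1-yl]prop-2-enoic acid | CC1=CC(OC)(OC)[C@@H](C(=C)C(=O)O)CC1=O | intermediate
6 | isopropenylmagnesium bromide (prop-1-en-2-ylmagnesium bromide) | CC(=C)[Mg]Br | starting material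
7 | acetaldehyde | CC=O | starting material
8 | bis(bromomagnesium) enolate–carboxylate of the 1,4-adduct (isopropenyl at C5 trans to the C7 side chain) | C=C(C)[C@@H]1C(OC)(OC)[C@@H](C(=C)C(=O)O[Mg]Br)CC(O[Mg]Br)=C1C | intermediate
9 | 2-[(1R,3S,4R)-4-(1-hydroxyethyl)-2,2-dimethoxy-4-methyl-5-oxo-3-(prop-1-en-2-yl)cyclohexyl]prop-2-enoic acid (carbinol epimers) | CC(O)[C@@]1(C)[C@H](C(C)=C)C(OC)(OC)[C@@H](C(=C)C(=O)O)CC1=O | intermediate
10 | 2-[(1R,3S,4S)-4-ethenyl-2,2-dimethoxy-4-methyl-5-oxo-3-(prop-1-en-2-yl)cyclohexyl]prop-2-enoic acid | C=C[C@@]1(C)[C@H](C(C)=C)C(OC)(OC)[C@@H](C(=C)C(=O)O)CC1=O | intermediate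
11 | trimethylsilyl 2-[(1R,4S,5S)-4-ethenyl-6,6-dimethoxy-4-methyl-5-(prop-1-en-2-yl)-3-(trimethylsilyloxy)cyclohex-2-en-1-yl]prop-2-enoate | C=C[C@@]1(C)[C@H](C(C)=C)C(OC)(OC)[C@@H](C(=C)C(=O)O[Si](C)(C)C)C=C1O[Si](C)(C)C | intermediate
12 | trimethylsilyl 2-[(1R,3S,4S,6S)-6-bromo-4-ethenyl-2,2-dimethoxy-4-methyl-5-oxo-3-(prop-1-en-2-yl)cyclohexyl]prop-2-enoate | C=C[C@@]1(C)[C@H](C(C)=C)C(OC)(OC)[C@@H](C(=C)C(=O)O[Si](C)(C)C)[C@H](Br)C1=O | intermediate
13 | 2-[(1R,3S,4S,5R,6S)-6-bromo-4-ethenyl-5-hydroxy-2,2-dimethoxy-4-methyl-3-(prop-1-en-2-yl)cyclohexyl]prop-2-enoic acid | C=C[C@@]1(C)[C@H](C(C)=C)C(OC)(OC)[C@@H](C(=C)C(=O)O)[C@H](Br)[C@@H]1O | intermediate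
14 | (3aS,5S,6S,7R,7aR)-6-ethenyl-7-hydroxy-4,4-dimethoxy-6-methyl-3-methylidene-5-(prop-1-en-2-yl)hexahydro-1-benzofuran-2(3H)-one | C=C[C@@]1(C)[C@H](C(C)=C)C(OC)(OC)[C@H]2C(=C)C(=O)O[C@H]2[C@@H]1O | intermediate
15 | tiglic acid ((2E)-2-methylbut-2-enoic acid) | C/C=C(\C)C(=O)O | starting material
16 | (2R)-2-methylbutanoic acid | CC[C@@H](C)C(=O)O | intermediate
17 | (3aS,5S,6S,7R,7aR)-6-ethenyl-4,4-dimethoxy-6-methyl-3-methylidene-2-oxo-5-(prop-1-en-2-yl)octahydro-1-benzofuran-7-yl (2R)-2-methylbutanoate | C=C[C@@]1(C)[C@H](C(C)=C)C(OC)(OC)[C@H]2C(=C)C(=O)O[C@H]2[C@@H]1OC(=O)[C@H](C)CC | intermediate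
18 | (3aS,5S,6S,7R,7aR)-6-ethenyl-6-methyl-3-methylidene-2,4-dioxo-5-(prop-1-en-2-yl)octahydro-1-benzofuran-7-yl (2R)-2-methylbutanoate | C=C[C@@]1(C)[C@H](C(C)=C)C(=O)[C@H]2C(=C)C(=O)O[C@H]2[C@@H]1OC(=O)[C@H](C)CC | intermediate
19 | (3aR,4S,5S,6S,7R,7aR)-6-ethenyl-4-hydroxy-6-methyl-3-methylidene-2-oxo-5-(prop-1-en-2-yl)octahydro-1-benzofuran-7-yl (2R)-2-methylbutanoate | C=C[C@@]1(C)[C@H](C(C)=C)[C@H](O)[C@H]2C(=C)C(=O)O[C@H]2[C@@H]1OC(=O)[C@H](C)CC | intermediate
20 | angelic acid ((2Z)-2-methylbut-2-enoic acid) | C/C=C(/C)C(=O)O | starting material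
21 | (2Z)-2-methylbut-2-enoic 2,4,6-trichlorobenzoic anhydride | C/C=C(/C)C(=O)OC(=O)c1c(Cl)cc(Cl)cc1Cl | intermediate
22 | (3aR,4S,5S,6S,7R,7aR)-6-ethenyl-6-methyl-3-methylidene-7-{[(2R)-2-methylbutanoyl]oxy}-2-oxo-5-(prop-1-en-2-yl)octahydro-1-benzofuran-4-yl (2Z)-2-methylbut-2-enoate | C=C[C@@]1(C)[C@H](C(C)=C)[C@H](OC(=O)/C(C)=C\C)[C@H]2C(=C)C(=O)O[C@H]2[C@@H]1OC(=O)[C@H](C)CC | intermediate
23 | (3aR,4S,5R,6S,7R,7aR)-6-ethenyl-6-methyl-3-methylidene-7-{[(2R)-2-methylbutanoyl]oxy}-2-oxo-5-(3-oxoprop-1-en-2-yl)octahydro-1-benzofuran-4-yl (2Z)-2-methylbut-2-enoate | C=C[C@@]1(C)[C@H](C(=C)C=O)[C@H](OC(=O)/C(C)=C\C)[C@H]2C(=C)C(=O)O[C@H]2[C@@H]1OC(=O)[C@H](C)CC | target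

## Step count and risks

Total steps: 11. Longest linear sequence: 10 (steps 1–6 and 8–11); step 7 is a one-step side branch.

The three steps most likely to fail:

**Step 2 (the proposed cross-Rauhut–Currier reaction).** The risks are acrylate self-dimerisation, attack at the wrong enone, low ee, and acid-triggered aromatisation of the adduct. The fallback uses known chemistry, sets out from 2 and returns at 5. Diallyl malonate is added to the unsubstituted enone of 2 under cinchona-derived bifunctional thiourea or primary-amine catalysis of the type established for malonate additions to cyclic enones. This gives diallyl 2-[(1R)-2,2-dimethoxy-4-methyl-5-oxocyclohex-3-en-1-yl]propanedioate F1. Pd(PPh3)4 with morpholine removes both allyl groups to give 2-[(1R)-2,2-dimethoxy-4-methyl-5-oxocyclohex-3-en-1-yl]propanedioic acid F2. Mannich-type decarboxylative methylenation of F2 (paraformaldehyde, Et2NH, dioxane, 60 °C) then gives the 2-substituted acrylic acid 5.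

**Step 5 (C9 configuration).** Hydride may attack the bromo ketone from the wrong face, or the carboxylate may displace bromide before reduction. The fallback sets out from 12 and returns at 14, and changes the order of events and the source of stereocontrol. Aqueous NaHCO3 work-up of 12 at rt hydrolyses the silyl ester and lets the carboxylate displace the activated α-bromide at once, giving the keto-lactone (3aS,5S,6S,7aR)-6-ethenyl-4,4-dimethoxy-6-methyl-3-methylidene-5-(prop-1-en-2-yl)tetrahydro-1-benzofuran-2,7(3H,7aH)-dione F3. The C9 ketone of F3 is then reduced under reagent control with (R)-Me-CBS (20 mol %) and catecholborane in toluene at −78 °C, a combination that leaves the alkenes alone, to give 14.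

**Step 9 (unmasking and reduction of the C6 ketone).** Ketone 18 can isomerise its β,γ-alkenes into conjugation, the hydride can come from the wrong face, and the α-methylene lactone can be reduced in conjugate fashion. The fallback sets out from 17 and returns at 19, and uses the classical amine masking of α-methylene lactones. Dimethylamine (2 M in THF, rt) adds to 17 to give the Mannich base (3aS,5S,6S,7R,7aR)-3-[(dimethylamino)methyl]-6-ethenyl-4,4-dimethoxy-6-methyl-2-oxo-5-(prop-1-en-2-yl)octahydro-1-benzofuran-7-yl (2R)-2-methylbutanoate F4. PPTS in wet acetone gives the corresponding 4-ketone F5, which no longer has an alkene next to C7. L-Selectride at −78 °C then gives the axial alcohol (4S)-3-[(dimethylamino)methyl]-4-hydroxy analogue F6. MeI in MeOH followed by NaHCO3 eliminates trimethylamine and regenerates the methylene lactone 19.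

## Further compounds

F1 | step 2 | diallyl 2-[(1R)-2,2-dimethoxy-4-methyl-5-oxocyclohex-3-en-1-yl]propanedioate | CC1=CC(OC)(OC)[C@@H](C(C(=O)OCC=C)C(=O)OCC=C)CC1=O
F2 | step 2 | 2-[(1R)-2,2-dimethoxy-4-methyl-5-oxocyclohex-3-en-1-yl]propanedioic acid | CC1=CC(OC)(OC)[C@@H](C(C(=O)O)C(=O)O)CC1=O
F3 | step 5 | (3aS,5S,6S,7aR)-6-ethenyl-4,4-dimethoxy-6-methyl-3-methylidene-5-(prop-1-en-2-yl)tetrahydro-1-benzofuran-2,7(3H,7aH)-dione | C=C[C@@]1(C)[C@H](C(C)=C)C(OC)(OC)[C@H]2C(=C)C(=O)O[C@H]2C1=O
F4 | step 9 | (3aS,5S,6S,7R,7aR)-3-[(dimethylamino)methyl]-6-ethenyl-4,4-dimethoxy-6-methyl-2-oxo-5-(prop-1-en-2-yl)octahydro-1-benzofuran-7-yl (2R)-2-methylbutanoate (C3 epimers) | C=C[C@@]1(C)[C@H](C(C)=C)C(OC)(OC)[C@H]2C(CN(C)C)C(=O)O[C@H]2[C@@H]1OC(=O)[C@H](C)CC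
F5 | step 9 | (3aS,5S,6S,7R,7aR)-3-[(dimethylamino)methyl]-6-ethenyl-6-methyl-2,4-dioxo-5-(prop-1-en-2-yl)octahydro-1-benzofuran-7-yl (2R)-2-methylbutanoate (C3 epimers) | C=C[C@@]1(C)[C@H](C(C)=C)C(=O)[C@H]2C(CN(C)C)C(=O)O[C@H]2[C@@H]1OC(=O)[C@H](C)CC
F6 | step 9 | (3aR,4S,5S,6S,7R,7aR)-3-[(dimethylamino)methyl]-6-ethenyl-4-hydroxy-6-methyl-2-oxo-5-(prop-1-en-2-yl)octahydro-1-benzofuran-7-yl (2R)-2-methylbutanoate (C3 epimers) | C=C[C@@]1(C)[C@H](C(C)=C)[C@H](O)[C@H]2C(CN(C)C)C(=O)O[C@H]2[C@@H]1OC(=O)[C@H](C)CC
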